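**Retrosynthetic overview**
1. Target 23 ⇐ silyl ether 22 ⇐ ester 18 by one anionic cascade: the γ-lactone and ring A (the cyclohexene) close together, then a methyl group is added in the same flask.
2. 18 ⇐ acid 16 + (R)-4-hydroxycyclopentenone 17, which brings the cyclopentane ring and the lactone oxygen.
3. 16 ⇐ alkenyl iodide 11 + (S)-4-silyloxycyclopentenone 12, which brings the future spiro ring (reductive conjugate addition, then enone regeneration).
4. 11 ⇐ Johnson–Claisen rearrangement of aldol 8 (1,3-chirality transfer sets the side-chain stereocentre and the Z-alkene) ⇐ asymmetric acetate aldol of iodo-dienal 4 ⇐ methacrolein 1.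
5. Ring order: the cyclopentane ring and the spiro ring are bought as enantiopure cyclopentenones; the lactone closes first and ring A second, both within step 9.

Assumption: 12 and 17 are purchased; CpTiCl(ODAG)2 (ODAG = 1,2:5,6-di-O-isopropylidene-α-D-glucofuranos-3-O-yl) is made beforehand from CpTiCl3 and diacetone-D-glucose and is not counted as a step.

**Step 1**
Reactants: 1 methacrolein; 2 (triphenylphosphoranylidene)acetaldehyde
Product: 3 (2E)-4-methylpenta-2,4-dienal
Conditions: 1 (4 equiv), toluene, 80 °C, sealed tube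
Reagents that add atoms: none
Why: Wittig olefination with a stabilised formyl ylide gives the E-enal, and the excess of cheap, volatile 1 suppresses a second homologation of 3.

**Step 2**
Reactants: 3 (2E)-4-methylpenta-2,4-dienal
Product: 4 (2Z)-2-iodo-4-methylpenta-2,4-dienal
Conditions: I2 (1.5 equiv), K2CO3 (1.2 equiv), DMAP (0.2 equiv), THF/H2O 1:1, 23 °C
Reagents that add atoms: iodine, II
Why: Nucleophile-catalysed α-iodination of an enal (Baylis–Hillman-type addition of DMAP, iodination of the enolate, E1cB loss of DMAP) returns the conjugated α-iodo enal as the Z isomer, with the formyl group still trans to the isopropenyl group.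

**Step 3**
Reactants: 4 (2Z)-2-iodo-4-methylpenta-2,4-dienal; 5 tert-butyl acetate
Product: 8 tert-butyl (3R,4Z)-3-hydroxy-4-iodo-6-methylhepta-4,6-dienoate, via lithium enolate 6 (not isolated), via titanium enolate 7 (not isolated)
Conditions: 5, LiN(iPr)2, Et2O, −78 °C; CpTiCl(ODAG)2 (1.2 equiv), −78 → −30 °C; then 4, −78 °C; aq NH4F
Reagents that add atoms: none
Why: Asymmetric acetate aldol addition with the diacetone-D-glucose-derived cyclopentadienyltitanium enolate (Duthaler reagent), which adds 1,2 to the enal on the Re face of the aldehyde and so sets the 3R carbinol (typically 90–96% ee with this reagent; configuration to be confirmed by Mosher analysis).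

**Step 4**
Reactants: 8 tert-butyl (3R,4Z)-3-hydroxy-4-iodo-6-methylhepta-4,6-dienoate; 9 trimethyl orthoacetate
Product: 11 1-tert-butyl 7-methyl (3Z,5S)-4-iodo-5-(prop-1-en-2-yl)hept-3-enedioate, via ketene acetal 10 (not isolated)
Conditions: 9 (10 equiv), EtCO2H (0.1 equiv), toluene, 110 °C, MeOH distilled off
Reagents that add atoms: none
Why: Johnson–Claisen rearrangement through a chair transition state with the CH2CO2tBu group equatorial transfers the 3R carbinol chirality suprafacially to the new 5S centre, installs the CH2CO2Me arm, and gives the trisubstituted alkene with CH2CO2tBu cis to iodine (3Z), as ring A requires.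

**Step 5**
Reactants: 11 1-tert-butyl 7-methyl (3Z,5S)-4-iodo-5-(prop-1-en-2-yl)hept-3-enedioate; 12 (4S)-4-(tert-butyldimethylsilyloxy)cyclopent-2-en-1-one
Product: 13 1-tert-butyl 7-methyl (3Z,5S)-4-[(1R,5S)-5-(tert-butyldimethylsilyloxy)-3-(triethylsilyloxy)cyclopent-2-en-1-yl]-5-(prop-1-en-2-yl)hept-3-enedioate
Conditions: 12 (1.5 equiv), NiCl2(dme) (10 mol %), neocuproine (10 mol %), Mn powder (2 equiv), Et3SiCl (1.5 equiv), DMF, 23 °C
Reagents that add atoms: chlorotriethylsilane, CC[Si](Cl)(CC)CC
Why: Nickel-catalysed reductive conjugate addition of an alkenyl halide to an enone (via a silyloxyallylnickel intermediate) forms the C–C bond at the β-carbon anti to OTBS under neutral conditions that tolerate both esters and gives a regiodefined silyl enol ether; the new ring stereocentre is erased in step 6.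

**Step 6**
Reactants: 13 (the triethylsilyl enol ether from step 5)
Product: 14 1-tert-butyl 7-methyl (3Z,5S)-4-[(5S)-5-(tert-butyldimethylsilyloxy)-3-oxocyclopent-1-en-1-yl]-5-(prop-1-en-2-yl)hept-3-enedioate
Conditions: Pd(OAc)2 (1.1 equiv), MeCN, 23 °C
Reagents that add atoms: none
Why: Saegusa–Ito oxidation of the regiodefined silyl enol ether can only eliminate toward the alkenyl-bearing carbon, so it restores the cyclopentenone as the 3-alkenyl-4-silyloxy enone without touching the OTBS centre.

**Step 7**
Reactants: 14 (the tert-butyl ester dienone from step 6)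
Product: 16 (3Z,5S)-4-[(5S)-5-(tert-butyldimethylsilyloxy)-3-oxocyclopent-1-en-1-yl]-7-methoxy-7-oxo-5-(prop-1-en-2-yl)hept-3-enoic acid, via trimethylsilyl ester 15 (not isolated)
Conditions: TMSOTf (3 equiv), 2,6-lutidine (5 equiv), CH2Cl2, 0 °C; pH 7 phosphate buffer
Reagents that add atoms: none
Why: Silyl triflate-mediated cleavage of the tert-butyl ester (loss of isobutene, then hydrolysis of the silyl ester) is buffered and non-protic, so the methyl ester, the TBS ether and the acid-sensitive isopropenyl/ester pair survive, and any silyl dienol ether formed at the dienone reverts on work-up.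

**Step 8**
Reactants: 16 (the acid from step 7); 17 (4R)-4-hydroxycyclopent-2-en-1-one
Product: 18 7-methyl 1-[(1R)-4-oxocyclopent-2-en-1-yl] (3Z,5S)-4-[(5S)-5-(tert-butyldimethylsilyloxy)-3-oxocyclopent-1-en-1-yl]-5-(prop-1-en-2-yl)hept-3-enedioate
Conditions: 17 (1.2 equiv), DCC (1.2 equiv), DMAP (0.1 equiv), CH2Cl2, 0 °C
Reagents that add atoms: none
Why: Steglich esterification at 0 °C acylates the secondary alcohol without eliminating the base-sensitive 4-acyloxycyclopentenone and leaves the carbinol configuration untouched; any migration of the β,γ-alkene into conjugation is harmless because all tautomers give the same extended enolate in step 9.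

**Step 9**
Reactants: 18 (the cyclopentenyl ester from step 8)
Product: 22 tert-butyldimethylsilyl ether of the target, via lithium trienolate 19 (not isolated), via lactone enolate 20 (not isolated), via tetracyclic enolate 21 (not isolated)
Conditions: LiN(SiMe3)2 (1.05 equiv), THF, −78 → −40 °C; then MeLi/CeCl3 (3 equiv, premixed), −78 °C; aq NH4Cl
Reagents that add atoms: methyllithium, [Li]C
Why: Proposed new method: LiN(SiMe3)2 removes the most acidic proton (C-2, α to the ester and ε to the dienone) to give an extended trienolate whose ester-bound carbon adds 5-exo to the tethered cyclopentenone on the face of the ester oxygen (cis-fused γ-lactone, side chain on the convex face); the ketone enolate so formed adds 6-exo to the β-carbon of the silyloxycyclopentenone anti to OTBS, closing ring A and setting the spiro quaternary centre; the terminal lithium enolate keeps the spiro-ring carbonyl masked while MeCeCl2 attacks the only free ketone from its convex face (methyl cis to the ring-fusion hydrogens); the closest known reaction types are the base-mediated intramolecular double Michael reaction (anionic formal Diels–Alder) of tethered enolate/enone pairs and organocerium addition to an enolisable ketone beside a ketone protected as its enolate.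

**Step 10**
Reactants: 22 tert-butyldimethylsilyl ether of the target
Product: 23 CNP0255095.1 (target)
Conditions: HF·pyridine, pyridine, THF, 0 → 23 °C
Reagents that add atoms: none
Why: Buffered fluoride desilylation frees the secondary alcohol without β-elimination of the β-hydroxy ketone, lactonisation of the isopropenyl ester or epimerisation at the lactone α-carbon.

**Compound list**
1 | methacrolein (2-methylprop-2-enal) | C=C(C)C=O | starting material
2 | (triphenylphosphoranylidene)acetaldehyde | O=CC=P(c1ccccc1)(c1ccccc1)c1ccccc1 | starting material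
3 | (2E)-4-methylpenta-2,4-dienal | C=C(C)/C=C/C=O | intermediate
4 | (2Z)-2-iodo-4-methylpenta-2,4-dienal | C=C(C)/C=C(\I)C=O | intermediate
5 | tert-butyl acetate | CC(=O)OC(C)(C)C | starting material
6 | lithium enolate of tert-butyl acetate | C=C([O-])OC(C)(C)C.[Li+] | intermediate
7 | cyclopentadienyl-bis(diacetone-D-glucos-3-O-yl)titanium enolate of tert-butyl acetate (Cp drawn σ-bonded) | C=C(OC(C)(C)C)O[Ti](C1C=CC=C1)(O[C@@H]1[C@H]2OC(C)(C)O[C@H]2O[C@@H]1[C@H]1COC(C)(C)O1)O[C@@H]1[C@H]2OC(C)(C)O[C@H]2O[C@@H]1[C@H]1COC(C)(C)O1 | intermediate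
8 | tert-butyl (3R,4Z)-3-hydroxy-4-iodo-6-methylhepta-4,6-dienoate | C=C(C)/C=C(\I)[C@H](O)CC(=O)OC(C)(C)C | intermediate
9 | trimethyl orthoacetate | CC(OC)(OC)OC | starting material
10 | tert-butyl (3R,4Z)-4-iodo-3-[(1-methoxyethenyl)oxy]-6-methylhepta-4,6-dienoate (mixed ketene acetal) | C=C(C)/C=C(\I)[C@H](OC(=C)OC)CC(=O)OC(C)(C)C | intermediate
11 | 1-tert-butyl 7-methyl (3Z,5S)-4-iodo-5-(prop-1-en-2-yl)hept-3-enedioate | C=C(C)[C@H](CC(=O)OC)/C(I)=C/CC(=O)OC(C)(C)C | intermediate
12 | (4S)-4-(tert-butyldimethylsilyloxy)cyclopent-2-en-1-one | C1=CC(=O)C[C@@H]1O[Si](C)(C)C(C)(C)C | starting material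
13 | 1-tert-butyl 7-methyl (3Z,5S)-4-[(1R,5S)-5-(tert-butyldimethylsilyloxy)-3-(triethylsilyloxy)cyclopent-2-en-1-yl]-5-(prop-1-en-2-yl)hept-3-enedioate | C=C(C)[C@H](CC(=O)OC)/C(=C/CC(=O)OC(C)(C)C)[C@H]1C=C(O[Si](CC)(CC)CC)C[C@@H]1O[Si](C)(C)C(C)(C)C | intermediate
14 | 1-tert-butyl 7-methyl (3Z,5S)-4-[(5S)-5-(tert-butyldimethylsilyloxy)-3-oxocyclopent-1-en-1-yl]-5-(prop-1-en-2-yl)hept-3-enedioate | C=C(C)[C@H](CC(=O)OC)/C(=C/CC(=O)OC(C)(C)C)C1=CC(=O)C[C@@H]1O[Si](C)(C)C(C)(C)C | intermediate
15 | trimethylsilyl ester of acid 16 | C=C(C)[C@H](CC(=O)OC)/C(=C/CC(=O)O[Si](C)(C)C)C1=CC(=O)C[C@@H]1O[Si](C)(C)C(C)(C)C | intermediate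
16 | (3Z,5S)-4-[(5S)-5-(tert-butyldimethylsilyloxy)-3-oxocyclopent-1-en-1-yl]-7-methoxy-7-oxo-5-(prop-1-en-2-yl)hept-3-enoic acid | C=C(C)[C@H](CC(=O)OC)/C(=C/CC(=O)O)C1=CC(=O)C[C@@H]1O[Si](C)(C)C(C)(C)C | intermediate
17 | (4R)-4-hydroxycyclopent-2-en-1-one | O[C@@H]1CC(=O)C=C1 | starting material
18 | 7-methyl 1-[(1R)-4-oxocyclopent-2-en-1-yl] (3Z,5S)-4-[(5S)-5-(tert-butyldimethylsilyloxy)-3-oxocyclopent-1-en-1-yl]-5-(prop-1-en-2-yl)hept-3-enedioate | C=C(C)[C@H](CC(=O)OC)/C(=C/CC(=O)O[C@@H]1CC(=O)C=C1)C1=CC(=O)C[C@@H]1O[Si](C)(C)C(C)(C)C | intermediate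
19 | lithium trienolate of 18 (drawn as the C-2 carbanion resonance form) | C=C(C)[C@H](CC(=O)OC)/C(=C/[CH-]C(=O)O[C@@H]1CC(=O)C=C1)C1=CC(=O)C[C@@H]1O[Si](C)(C)C(C)(C)C.[Li+] | intermediate
20 | lithium enolate of the cis-fused bicyclic γ-lactone cyclopentanone (first Michael adduct; dienone side chain intact) | C=C(C)[C@H](CC(=O)OC)/C(=C/[C@H]1C(=O)O[C@@H]2CC([O-])=C[C@@H]21)C1=CC(=O)C[C@@H]1O[Si](C)(C)C(C)(C)C.[Li+] | intermediate
21 | lithium enolate of the tetracyclic diketone (enolate in the spiro ring; cyclopentanone carbonyl free) | C=C(C)[C@H](CC(=O)OC)C1=C[C@H]2C(=O)O[C@@H]3CC(=O)[C@@H]([C@@H]32)[C@]12C=C([O-])C[C@@H]2O[Si](C)(C)C(C)(C)C.[Li+] | intermediate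
22 | tert-butyldimethylsilyl ether of the target (spiro-ring secondary OH silylated) | C=C(C)[C@H](CC(=O)OC)C1=C[C@H]2C(=O)O[C@@H]3C[C@](C)(O)[C@@H]([C@@H]32)[C@]12CC(=O)C[C@@H]2O[Si](C)(C)C(C)(C)C | intermediate
23 | CNP0255095.1: methyl (3S)-4-methyl-3-(tetracyclic spiro-lactone)pent-4-enoate; lactone α-CH R; three-ring junction CH R; lactone OCH R; C(CH3)OH S; cyclopentane/ring A junction CH S; spiro carbon R; CHOH S | C=C(C)[C@H](CC(=O)OC)C1=C[C@H]2C(=O)O[C@@H]3C[C@](C)(O)[C@@H]([C@@H]32)[C@]12CC(=O)C[C@@H]2O | target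

**Step count and risks**
Total step count: 10. Longest linear sequence: 10 steps (1 → 23); 12 and 17 enter convergently.

Steps most likely to fail:

Step 9 (cascade plus in-flask methylation). The amide base may also deprotonate next to a ketone and trigger β-elimination of the acyloxy or silyloxy group. The second Michael addition may be slow or unselective at the lactone α-carbon or the spiro centre. Proton transfer may unmask the spiro-ring ketone before the methyl addition. The fallback sets out from 18 and returns to the route at 23. Treat 18 with LiN(SiMe3)2 and Me3SiCl at −78 °C so that only the first Michael addition occurs and is trapped as the bicyclic lactone trimethylsilyl enol ether F1. Close ring A separately by a Lewis-acid Mukaiyama–Michael addition with silyl transfer (Me3SiNTf2 cat., CH2Cl2, −78 °C), giving the tetracyclic ketone silyl enol ether F2 with the spiro-ring carbonyl still masked. Add MeLi/CeCl3 to obtain the tertiary carbinol F3, and remove both silyl groups with HF·pyridine to reach 23.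

Step 5 (reductive conjugate addition). The hindered, α-branched alkenyl iodide may couple slowly, isomerise or be reduced. The fallback sets out from 11 (with 12) and returns at 14. Miyaura borylation of 11 (B2pin2, PdCl2(dppf), KOAc, DMSO, 80 °C) gives the alkenyl boronate F4. An oxidative boron-Heck coupling of F4 with 12 under divalent-palladium catalysis (Pd(OAc)2 10 mol %, 2,9-dimethyl-1,10-phenanthroline, O2, DMF, 50 °C) installs the alkenyl group at the β-carbon and regenerates the enone by β-hydride elimination, giving 14 directly and bypassing 13 and step 6.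

Step 2 (α-iodination of the dienal). The nucleophilic catalyst may add 1,6 or polymerise the volatile dienal. The fallback sets out from 1 and returns at 4. Wittig olefination of 1 with the α-iodo ylide generated from Ph3P=CHCO2Et and N-iodosuccinimide gives ethyl (2Z)-2-iodo-4-methylpenta-2,4-dienoate F5. Reduction with iBu2AlH gives (2Z)-2-iodo-4-methylpenta-2,4-dien-1-ol F6, and MnO2 oxidation gives 4, replacing steps 1 and 2.

**Further compounds**
F1 | step 9 | bicyclic γ-lactone trimethylsilyl enol ether (first Michael adduct of 18 trapped on the cyclopentanone oxygen) | C=C(C)[C@H](CC(=O)OC)/C(=C/[C@H]1C(=O)O[C@@H]2CC(O[Si](C)(C)C)=C[C@@H]21)C1=CC(=O)C[C@@H]1O[Si](C)(C)C(C)(C)C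
F2 | step 9 | tetracyclic ketone with the spiro-ring carbonyl as its trimethylsilyl enol ether | C=C(C)[C@H](CC(=O)OC)C1=C[C@H]2C(=O)O[C@@H]3CC(=O)[C@@H]([C@@H]32)[C@]12C=C(O[Si](C)(C)C)C[C@@H]2O[Si](C)(C)C(C)(C)C
F3 | step 9 | tertiary methyl carbinol from F2 (spiro-ring trimethylsilyl enol ether and OTBS retained) | C=C(C)[C@H](CC(=O)OC)C1=C[C@H]2C(=O)O[C@@H]3C[C@](C)(O)[C@@H]([C@@H]32)[C@]12C=C(O[Si](C)(C)C)C[C@@H]2O[Si](C)(C)C(C)(C)C
F4 | step 5 | 1-tert-butyl 7-methyl (3E,5R)-5-(prop-1-en-2-yl)-4-(4,4,5,5-tetramethyl-1,3,2-dioxaborolan-2-yl)hept-3-enedioate | C=C(C)[C@H](CC(=O)OC)/C(B1OC(C)(C)C(C)(C)O1)=C/CC(=O)OC(C)(C)C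
F5 | step 2 | ethyl (2Z)-2-iodo-4-methylpenta-2,4-dienoate | C=C(C)/C=C(\I)C(=O)OCC
F6 | step 2 | (2Z)-2-iodo-4-methylpenta-2,4-dien-1-ol | C=C(C)/C=C(\I)CO
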